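## The problem

The target (18) is a depsidone with no stereocenter. Two benzene rings are bridged by an ester and an ether oxygen into a seven-membered dioxepinone, and ring B also carries a fused 2,2-dimethylpyran-4-one. All of the difficulty is in substitution pattern and hindrance.

Ring A is pentasubstituted. Its carbons are numbered here C1 (methyl), C2 (H), C3 (hydroxyl), C4 (formyl), C5 (ether oxygen) and C6 (lactone carbonyl). Ring B is hexasubstituted, with four contiguous oxygens that each have a different partner. In chromanone numbering these are O1 of the pyranone, the free 8-OH, the 7-O aryl ether and the 6-O ester, next to the 5-methyl and the C4 ketone.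

Both bridge bonds are flanked by ortho substituents on both rings, so esterification or etherification between two finished rings is a crowded medium-ring closure. The aryl ester is opened by hydroxide, alkoxide and amines. The β-aryloxy ketone can open by retro-oxa-Michael reaction under strong base. The ortho-hydroxy aldehyde and the electron-rich ring B are sensitive to oxidants.

The feature that opens a short route is that the six ring A carbons fall into three two-carbon units that look like alkynes: C6/C1 (a but-2-ynoate), C5/C4 (an ynol ether of a masked propynal) and C2/C3 (an alkoxyacetylene). C5 and C6 are also the two ring A members of the seven-membered ring, and they hang through O and O–C(=O) on the adjacent ring B carbons C7 and C6.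

## Retrosynthesis

**18 ⇒ 17 ⇒ 16.** The two phenols and the aldehyde are masked to the end. The cuts are two O–alkyl bonds (ring A ethyl ether, ring B methyl ether) and the diethyl acetal in 16. These masks cost no steps to install: the ethyl comes with alkyne 15, the methyl is already in quinone 1, and the acetal comes with aldehyde 8. The forward steps need mild aqueous acid (16 → 17) and a Lewis acid that spares the lactone (17 → 18).

**16 ⇒ 14 + 15 (key step).** Three ring A bonds are cut: C5–C6, C1–C2 and C3–C4. The neighbouring cuts, the lactone C–O bond or the diaryl ether C–O bond, would need both fully substituted rings made first and then joined at hindered positions. The alkyne cut instead gives 14, which has a single aromatic ring, and the commercial alkyne 15. It brings in every ring A substituent already in place and closes the medium ring by carbon–carbon bond formation. The forward reaction must close a seven-membered ring in the metallacycle-forming step and insert 15 in one orientation.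

**14 ⇒ 12 + 13, 12 ⇒ 11.** The ester C–O bond is cut last in the backward sense. The aryl ynoate is the most labile group of 14, and an acyl group beside a free phenoxide would migrate, so acid 13 goes on only after the 7-oxygen is capped as the ynol ether. Phenol 12 is released from allyl ether 11. Allyl is chosen because it cannot migrate between the ortho oxygens, survives base, and is removed by zerovalent palladium without acid, which the ynol ether and acetal would not tolerate.

**11 ⇒ 10 ⇒ 7 + 9, 9 ⇒ 8.** The C(sp)–O bond of the ynol ether is not made directly. It is traced to the C(sp2)–O bond of bromoenol ether 10, from copper-catalysed vinylation of phenol 7 with dibromoalkene 9, followed by dehydrobromination. Alkene 9 is one step from aldehyde 8. The 6-oxygen must be capped here, because a free catechol would displace the second bromide and close a benzodioxole. This is the reason for the allyl group.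

**7 ⇒ 6 ⇒ 5.** The three ring B oxygens are told apart by their position. In chromanone 5 the 6-OH is the only free phenol and takes the allyl group (6). The 7-methoxy is the only one para to the ketone, so nucleophilic demethylation should remove it alone (7). The 8-methoxy stays as the final protecting group.

**5 ⇒ 2 + 3, 2 ⇒ 1.** The pyranone is cut at the aryl–acyl bond and the O1–C2 bond, giving hydroquinone 2 and acid 3. Compound 2 has a single unsubstituted carbon, flanked by a hydroxyl, so the annulation has no regiochemical choice. Quinone 1 already holds all four oxygens and the methyl group of ring B.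

## Roads not taken

**Alternative 1: ring B by cyclobutenone ring expansion.** Ring B is cut between the future ester-oxygen carbon and the methyl-bearing carbon. This leads back to a 4-hydroxy-4-propenylcyclobutenone (A1) built from a squarate, a ring A phenol and a propenyl metal reagent.
- Forward step: heating A1 opens it to a dienylketene, whose 6π-electrocyclisation gives hydroquinone diaryl ether A2.
- Merits: the reaction type is well established. The diaryl ether is made by simple addition–elimination on the squarate instead of a hindered coupling, and the ring B oxygens emerge differentiated. In precedent this road is stronger than the chosen one.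
- Weak points: the organometallic must add to one particular carbonyl of an unsymmetrical squarate, in the presence of the ring A ester, and A2 is an air-sensitive hydroquinone. After A2 the hindered seven-membered lactonisation, the pyranone annulation, formylation of ring A (two open positions) and two demethylations still remain.
- Comparison: the chosen plan has an unprecedented key step. In return, no substituent has to be placed on ring A by late electrophilic substitution, and no hindered lactonisation is needed.

**Alternative 2: oxidative lactonisation through an ortho-quinone.** The cut is the bond between the ester oxygen and ring B. The precursor is catechol acid A3.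
- Forward step: Ag2O oxidises the catechol to the ortho-quinone, and the carboxylic acid adds in conjugate fashion to the unsubstituted carbon beside the ether carbon. This gives depsidone A4.
- Merits: it is the shortest way to a depsidone core, needs no protecting groups, and makes the crowded ester bond by a favourable intramolecular addition while installing the fourth ring B oxygen. In brevity to the core it beats the chosen plan.
- Weak points: A4 lacks the pyranone and the formyl group. The later acylation would have to pick the single ring B position over two activated ring A positions, and the formylation would again face a choice on ring A, all on a polyphenol with a base-labile lactone. The ortho-quinone can also be attacked elsewhere or dimerise.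
- Comparison: the chosen plan builds the pyranone on an isolated ring B with only one open position and carries the formyl carbon in from the start.

**Alternative 3: tethered macrocycle and transannular Ullmann etherification.** The cut is the ring A C5–O bond of the diaryl ether. The precursor is the ten-membered bromo phenol A5, in which the future formyl carbon is tied as a benzyl ether to the ring B 8-oxygen.
- Forward step: CuI with N,N-dimethylglycine and Cs2CO3 closes the ether across the macrocycle to the bridged depsidone A6.
- Merits: every reaction type is known, every substituent position is fixed by unambiguous chemistry, and the tether protects both the 8-OH and the formyl oxidation level. In reliability it is the better road.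
- Weak points: it is the longest road. The pentasubstituted ring A bromide needs its own synthesis, and a ten-membered ring must be closed under dilution. The coupling is at a di-ortho-substituted bromide with the lactone exposed to hot carbonate, and an oxidative untethering follows.
- Comparison: the chosen plan is about half as long and makes ring A from three simple alkynes, at the price of one unproven step.

Key step: step 10

Assumption: the target has no stereogenic element, so no descriptors are needed apart from the alkene geometry of 10. Aldehyde 8 and alkyne 15 (as a hexane solution) are taken as commercial.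

## Route

Step 1
Reactants: 1 2,3-dimethoxy-5-methyl-1,4-benzoquinone
Product: 2 2,3-dimethoxy-5-methylbenzene-1,4-diol
Conditions: Na2S2O4, EtOAc/H2O, rt
Reagents that add atoms: none
Why: Dithionite reduction of a benzoquinone to its hydroquinone; the product is used at once to avoid re-oxidation.

Step 2
Reactants: 2 2,3-dimethoxy-5-methylbenzene-1,4-diol; 3 3-methylbut-2-enoic acid
Product: 5 6-hydroxy-7,8-dimethoxy-2,2,5-trimethylchroman-4-one, via aryl enone 4 (not isolated)
Conditions: P2O5/MeSO3H (Eaton's reagent), 70 °C
Reagents that add atoms: none
Why: Friedel–Crafts acylation through the mixed anhydride of 3 at the only unsubstituted carbon of 2 gives enone 4, and the flanking hydroxyl closes the pyranone by oxa-Michael addition (standard chroman-4-one annulation); the other hydroxyl stays free as the 6-OH.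

Step 3
Reactants: 5 6-hydroxy-7,8-dimethoxy-2,2,5-trimethylchroman-4-one
Product: 6 6-(allyloxy)-7,8-dimethoxy-2,2,5-trimethylchroman-4-one
Conditions: allyl bromide, K2CO3, DMF, 50 °C
Reagents that add atoms: allyl bromide, C=CCBr
Why: Williamson etherification of the only phenol; carbonate is too weak to open the pyranone, and the allyl group cannot migrate to the neighbouring oxygen later.

Step 4
Reactants: 6 6-(allyloxy)-7,8-dimethoxy-2,2,5-trimethylchroman-4-one
Product: 7 6-(allyloxy)-7-hydroxy-8-methoxy-2,2,5-trimethylchroman-4-one
Conditions: LiCl, DMF, 140 °C; dilute HCl work-up
Reagents that add atoms: none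
Why: SN2 demethylation by chloride, a known reaction of aryl methyl ethers activated by an ortho or para acyl group; only the 7-methoxy is para to the ketone, so only its phenoxide is a good leaving group, and the 8-methoxy and the unactivated allyl ether should remain.

Step 5
Reactants: 8 2,2-diethoxyacetaldehyde
Product: 9 1,1-dibromo-3,3-diethoxyprop-1-ene
Conditions: CBr4, PPh3, Zn, CH2Cl2, rt
Reagents that add atoms: carbon tetrabromide, BrC(Br)(Br)Br
Why: Ramirez dibromo-olefination (first stage of the Corey–Fuchs sequence); the zinc variant keeps acidic phosphonium bromide out of the flask, so the acetal survives.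

Step 6
Reactants: 7 6-(allyloxy)-7-hydroxy-8-methoxy-2,2,5-trimethylchroman-4-one; 9 1,1-dibromo-3,3-diethoxyprop-1-ene
Product: 10 6-(allyloxy)-7-{[(Z)-1-bromo-3,3-diethoxyprop-1-en-1-yl]oxy}-8-methoxy-2,2,5-trimethylchroman-4-one
Conditions: CuI (10 mol%), 2,2'-bipyridine (20 mol%), K3PO4, toluene, 110 °C
Reagents that add atoms: none
Why: Copper-catalysed vinylic substitution of a gem-dibromoalkene by a phenol (monovalent copper with bipyridine); the bromine trans to the substituent is replaced, which should give the Z bromoenol ether, and the capped 6-oxygen cannot attack the second bromide.

Step 7
Reactants: 10 the Z bromoenol ether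
Product: 11 6-(allyloxy)-7-[(3,3-diethoxyprop-1-yn-1-yl)oxy]-8-methoxy-2,2,5-trimethylchroman-4-one
Conditions: KOtBu, 1,4-dioxane, rt; pH 7 buffer work-up
Reagents that add atoms: none
Why: E2 dehydrobromination with hydrogen and bromine anti-periplanar in the Z isomer, the usual second stage of this ynol ether synthesis; the ketone is only reversibly enolised and should be recovered on buffered work-up.

Step 8
Reactants: 11 the allyl-protected ynol ether
Product: 12 7-[(3,3-diethoxyprop-1-yn-1-yl)oxy]-6-hydroxy-8-methoxy-2,2,5-trimethylchroman-4-one
Conditions: Pd(PPh3)4 (5 mol%), morpholine, THF, 0 °C to rt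
Reagents that add atoms: none
Why: Tsuji–Trost deallylation: zerovalent palladium ionises the allyl aryl ether and morpholine takes up the allyl group; no acid is present, so the ynol ether and acetal should survive, and the phenol is carried on without storage.

Step 9
Reactants: 12 the free 6-phenol; 13 but-2-ynoic acid
Product: 14 7-[(3,3-diethoxyprop-1-yn-1-yl)oxy]-8-methoxy-2,2,5-trimethyl-4-oxochroman-6-yl but-2-ynoate
Conditions: DIC, DMAP (cat.), CH2Cl2, −20 to 0 °C
Reagents that add atoms: none
Why: Steglich esterification; the acid is premixed with the carbodiimide so the ynol ether does not meet free carboxylic acid, and low temperature with little DMAP limits isomerisation of the ynoate to the allenoate.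

Step 10
Reactants: 14 the ring B diyne; 15 ethoxyacetylene
Product: 16 the depsidone with the ring A oxygen as ethyl ether, the formyl group as diethyl acetal and the ring B 8-oxygen as methyl ether
Conditions: [Rh(cod)2]BF4 (10 mol%), rac-BINAP (10 mol%), H2 pre-activation, CH2Cl2, rt, slow addition of 15 (3 equiv)
Reagents that add atoms: none
Why: Proposed new method: cationic monovalent rhodium with BINAP should bind the electron-poor ynoate and the electron-rich ynol ether of 14, couple them oxidatively to a rhodacyclopentadiene of trivalent rhodium (new bond between the ynoate α-carbon and the oxygen-bearing ynol ether carbon), insert 15 and release ring A by reductive elimination; the closest known reaction type is the rhodium-catalysed (2+2+2) cycloaddition of tethered diynes with monoalkynes, ynol ethers included, which has not been shown for an ester/ynol-ether tether that closes a seven-membered ring. The seven-membered lactone closes in the oxidative coupling, as the ring fused to the rhodacycle, with its five tether atoms (O, two ring B carbons, O, C=O) held cisoid by the ortho-disubstituted benzene. Ring A closes afterwards by alkyne insertion and carbon–carbon reductive elimination. No stereocenter is formed. The selectivity needed is the orientation of 15: its unsubstituted, nucleophilic carbon must join the methyl-bearing carbon, which is the electrophilic β-carbon of the enoate in the rhodacycle, and its oxygen-bearing carbon must join the acetal-bearing carbon, which is the nucleophilic β-carbon of an enol ether. This polar match from the push–pull substitution of 14 is expected to outweigh the steric preference for ethoxy beside methyl. Slow addition of 15 should hold back its own trimerisation, and dilution the dimerisation of 14.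

Step 11
Reactants: 16 the protected depsidone acetal
Product: 17 the depsidone aldehyde with ring A ethyl ether and ring B methyl ether
Conditions: 1 M HCl, THF, rt
Reagents that add atoms: water, O
Why: Acid-catalysed hydrolysis of an aryl diethyl acetal; the aryl ester, aryl ethers and pyranone are stable to dilute acid at room temperature.

Step 12
Reactants: 17 the depsidone aldehyde
Product: 18 the target, CNP0271978.0
Conditions: BCl3, CH2Cl2, −78 to 0 °C; then H2O
Reagents that add atoms: none
Why: Lewis-acid ether cleavage: BCl3 chelated between the formyl oxygen and the ortho ethoxy group removes that ethyl, and the 8-methoxy, twisted out of plane between two oxygens, is the crowded kind of methyl ether that BCl3 also cleaves at low temperature; the lactone and the tertiary pyranone ether should survive if the mixture is kept cold.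

## Compound list

1 | 2,3-dimethoxy-5-methyl-1,4-benzoquinone (ubiquinone-0) | COC1=C(OC)C(=O)C(C)=CC1=O | starting material
2 | 2,3-dimethoxy-5-methylbenzene-1,4-diol | COc1c(O)cc(C)c(O)c1OC | intermediate
3 | 3-methylbut-2-enoic acid | CC(C)=CC(O)=O | starting material
4 | 1-(2,5-dihydroxy-3,4-dimethoxy-6-methylphenyl)-3-methylbut-2-en-1-one | CC(C)=CC(=O)c1c(C)c(O)c(OC)c(OC)c1O | intermediate
5 | 6-hydroxy-7,8-dimethoxy-2,2,5-trimethylchroman-4-one | Cc1c(O)c(OC)c(OC)c2OC(C)(C)CC(=O)c12 | intermediate
6 | 6-(allyloxy)-7,8-dimethoxy-2,2,5-trimethylchroman-4-one | Cc1c(OCC=C)c(OC)c(OC)c2OC(C)(C)CC(=O)c12 | intermediate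
7 | 6-(allyloxy)-7-hydroxy-8-methoxy-2,2,5-trimethylchroman-4-one | Cc1c(OCC=C)c(O)c(OC)c2OC(C)(C)CC(=O)c12 | intermediate
8 | 2,2-diethoxyacetaldehyde | CCOC(OCC)C=O | starting material
9 | 1,1-dibromo-3,3-diethoxyprop-1-ene | CCOC(OCC)C=C(Br)Br | intermediate
10 | 6-(allyloxy)-7-{[(Z)-1-bromo-3,3-diethoxyprop-1-en-1-yl]oxy}-8-methoxy-2,2,5-trimethylchroman-4-one | Cc1c(OCC=C)c(O/C(Br)=C/C(OCC)OCC)c(OC)c2OC(C)(C)CC(=O)c12 | intermediate
11 | 6-(allyloxy)-7-[(3,3-diethoxyprop-1-yn-1-yl)oxy]-8-methoxy-2,2,5-trimethylchroman-4-one | Cc1c(OCC=C)c(OC#CC(OCC)OCC)c(OC)c2OC(C)(C)CC(=O)c12 | intermediate
12 | 7-[(3,3-diethoxyprop-1-yn-1-yl)oxy]-6-hydroxy-8-methoxy-2,2,5-trimethylchroman-4-one | Cc1c(O)c(OC#CC(OCC)OCC)c(OC)c2OC(C)(C)CC(=O)c12 | intermediate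
13 | but-2-ynoic acid | CC#CC(O)=O | starting material
14 | 7-[(3,3-diethoxyprop-1-yn-1-yl)oxy]-8-methoxy-2,2,5-trimethyl-4-oxochroman-6-yl but-2-ynoate | CC#CC(=O)Oc1c(C)c2c(c(OC)c1OC#CC(OCC)OCC)OC(C)(C)CC2=O | intermediate
15 | ethoxyacetylene | CCOC#C | starting material
16 | depsidone with ring A ethyl ether, formyl as diethyl acetal, ring B 8-methyl ether | Cc1cc(OCC)c(C(OCC)OCC)c2c1C(=O)Oc1c(C)c3c(c(OC)c1O2)OC(C)(C)CC3=O | intermediate
17 | depsidone aldehyde with ring A ethyl ether and ring B 8-methyl ether | Cc1cc(OCC)c(C=O)c2c1C(=O)Oc1c(C)c3c(c(OC)c1O2)OC(C)(C)CC3=O | intermediate
18 | CNP0271978.0 | Cc1cc(O)c(C=O)c2c1C(=O)Oc1c(C)c3c(c(O)c1O2)OC(C)(C)CC3=O | target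

## Step count and least certain steps

Total step count: 12. Longest linear sequence: 11 steps (1 to 18 through steps 1–4 and 6–12); step 5 is a one-step side branch.

**Step 10 (key step, new method).** Two things are most likely to fail. The first is insertion of 15 in the reverse orientation, because the acetal-bearing end of the rhodacycle is the more crowded one. The second is failure of the oxidative coupling to close the seven-membered ring, leaving 15 to trimerise on its own.

The fallback uses known chemistry only and sets out from phenol 7. Its phenoxide (K2CO3, DMF, 80 °C) displaces the fluoride of allyl 4-ethoxy-2-fluoro-3-formyl-6-methylbenzoate F1 in an SNAr reaction. F1 is a ring A block activated by the ortho formyl and ortho ester groups; it would have to be made separately. The product is diaryl ether F2. Pd(PPh3)4 with morpholine removes both allyl groups to give hydroxy acid F3, and carbodiimide lactonisation (DCC, pyridine) closes the seven-membered ring. The route is rejoined at 17.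

**Step 8.** The liberated phenol, or its ammonium phenoxide, may add across the neighbouring ynol ether triple bond in a five-membered ring closure. The amine scavenger may also add to the ynol ether.

The fallback sets out from 11 and never frees the oxygen. Deallylation with Pd(PPh3)4 and N,N-dimethyltrimethylsilylamine as a silylating allyl scavenger should deliver trimethylsilyl ether F4. F4 is then acylated under the conditions of step 9 with a catalytic amount of n-Bu4NF, so the phenoxide appears only in the presence of the activated acid. The route is rejoined at 14.

**Step 4.** The electron-rich ring may make chloride demethylation slow, and forcing it risks loss of the allyl group or cleavage at the wrong methoxy.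

The fallback sets out from 5 and reverses the order. NaSEt in DMF demethylates the free phenol 5 at the 7-position to give 6,7-dihydroxy-8-methoxy-2,2,5-trimethylchroman-4-one F5. Its dianion (NaH, 2.2 equiv, DMSO) is then treated with one equivalent of allyl bromide. Alkylation should occur at the more basic 6-oxide, as is known for catechols with a para acyl group. The route is rejoined at 7.

**Step 2.** Ring alkylation by the protonated alkene of 3, followed by lactonisation, may compete with acylation. The hydroquinone may also oxidise in the hot acid.

The fallback sets out from 2. Friedel–Crafts acetylation (AcOH, BF3·OEt2, 90 °C) gives 1-(2,5-dihydroxy-3,4-dimethoxy-6-methylphenyl)ethan-1-one F6. Kabbe condensation with acetone and pyrrolidine then builds the 2,2-dimethylpyranone. The route is rejoined at 5.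

## Further compounds

F1 | step 10 | allyl 4-ethoxy-2-fluoro-3-formyl-6-methylbenzoate | C=CCOC(=O)c1c(C)cc(OCC)c(C=O)c1F
F2 | step 10 | allyl 2-{[6-(allyloxy)-8-methoxy-2,2,5-trimethyl-4-oxochroman-7-yl]oxy}-4-ethoxy-3-formyl-6-methylbenzoate | C=CCOC(=O)c1c(C)cc(OCC)c(C=O)c1Oc1c(OC)c2OC(C)(C)CC(=O)c2c(C)c1OCC=C
F3 | step 10 | 4-ethoxy-3-formyl-2-[(6-hydroxy-8-methoxy-2,2,5-trimethyl-4-oxochroman-7-yl)oxy]-6-methylbenzoic acid | OC(=O)c1c(C)cc(OCC)c(C=O)c1Oc1c(OC)c2OC(C)(C)CC(=O)c2c(C)c1O
F4 | step 8 | 7-[(3,3-diethoxyprop-1-yn-1-yl)oxy]-8-methoxy-2,2,5-trimethyl-6-(trimethylsilyloxy)chroman-4-one | Cc1c(O[Si](C)(C)C)c(OC#CC(OCC)OCC)c(OC)c2OC(C)(C)CC(=O)c12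
F5 | step 4 | 6,7-dihydroxy-8-methoxy-2,2,5-trimethylchroman-4-one | Cc1c(O)c(O)c(OC)c2OC(C)(C)CC(=O)c12
F6 | step 2 | 1-(2,5-dihydroxy-3,4-dimethoxy-6-methylphenyl)ethan-1-one | CC(=O)c1c(C)c(O)c(OC)c(OC)c1O
A1 | alternative 1 | methyl 2-{[3-hydroxy-2-methoxy-4-oxo-3-((E)-prop-1-enyl)cyclobut-1-en-1-yl]oxy}-4-methoxy-6-methylbenzoate | COC(=O)c1c(C)cc(OC)cc1OC1=C(OC)C(O)(/C=C/C)C1=O
A2 | alternative 1 | methyl 2-(2,5-dihydroxy-6-methoxy-3-methylphenoxy)-4-methoxy-6-methylbenzoate | COC(=O)c1c(C)cc(OC)cc1Oc1c(O)c(C)cc(O)c1OC
A3 | alternative 2 | 2-(2,3-dihydroxy-5-methylphenoxy)-4-hydroxy-6-methylbenzoic acid | Cc1cc(O)cc(Oc2cc(C)cc(O)c2O)c1C(=O)O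
A4 | alternative 2 | 3,6,7-trihydroxy-1,9-dimethyldibenzo[b,e][1,4]dioxepin-11-one | Cc1cc(O)cc2c1C(=O)Oc1c(C)cc(O)c(O)c1O2
A5 | alternative 3 | ten-membered macrolactone bromo phenol with the benzyl ether tether | Cc1cc(OC)c2c(Br)c1C(=O)Oc1c(C)c3c(c(OC2)c1O)OC(C)(C)CC3=O
A6 | alternative 3 | tether-bridged depsidone | Cc1cc(OC)c2c3c1C(=O)Oc1c(C)c4c(c(c1O3)OC2)OC(C)(C)CC4=O
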